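The runs are calculated from invented constants; scatter was added.

The alder flask at 30 °C is slow enough to watch G turn into D over minutes, while the D readings of the maple flask at 65 °C show no rise after 10.0 s, its first reading.

| flask | G | J | temperature | remark | time |
|---|---|---|---|---|---|
| alder | 10 mM | 12 mM | 30 °C | run made earlier |  |
| maple | 15 mM | 12 mM | 65 °C | run made earlier |  |
| epsilon | 20 mM | 12.0 mM | 35 °C |  | 4.0 min |
| theta | 20 mM | 12.0 mM |  | at 35 °C until 80 s, from then on at 95 °C | 4.0 min |
| gamma | 20 mM | 12.0 mM | 65 °C |  | 4.0 min |
| alpha | 20 mM | 12.0 mM | 95 °C |  | 4.0 min |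

alder run (percent of the G charged)

| time / min | D / % | G / % |
|---|---|---|
| 0.500 | 18.1 | 80.5 |
| 1.00 | 28.1 | 70.1 |
| 1.33 | 33.3 | 64.3 |
| 2.00 | 36.3 | 58.5 |
| 2.50 | 39.8 | 52.5 |
| 3.00 | 44.0 | 51.6 |

maple run (percent of the G charged)

| time / s | D / % | G / % |
|---|---|---|
| 10.0 | 16.4 | 83.9 |
| 12.0 | 13.9 | 83.4 |
| 20.0 | 17.8 | 82.4 |
| 25.0 | 15.4 | 80.7 |
| 40.0 | 13.3 | 80.2 |

(each reading ± 1 percentage point)

- the flask that comes out highest in amount of D, in percent of the G charged, or "all alike" when all lie within 1.5 percentage points (epsilon / theta / gamma / alpha / all alike)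
- D at the end, in percent of the G charged, epsilon
- D at the end, in percent of the G charged, theta
- D at the end, in percent of the G charged, gamma
- D at the end, in percent of the G charged, alpha



G and D together sink in the maple flask, to 93.5 % of the G charged at its last reading. We take this loss to be one G and one D going off together. Counting steps in place of minutes then removes time. Each G + J step moves G minus D down by 2 units, and each loss step leaves it where it stands. So G minus D, in percent of the G charged, is a tally of J: half of its drop from 100 is the J taken by G.

In the maple flask the tally reads 67.5 % at 10.0 s and 66.9 % at 40.0 s, flat within the scatter, with a mean of 66.8 %. So by these readings G took about 2.49 mM of the 12 mM of J, and within the scatter no more after the first reading. The alder flask, with less G, had taken 4.62 mM by its last reading, more than maple. We therefore read the other 9.51 mM of maple's J as gone by a side road that heat favours, and we put epsilon, the cool flask at 20 mM of G, first.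

In the rate of J towards G over the rate of J down the side road, time drops out again. This selectivity factor, taken as an average over the run, reads 0.262 in the maple flask, with the scatter of the readings on it. If the side road needs no G, the factor grows in step with G, so gamma, at the same temperature and the same charge of J, has about 0.350. We then reckon that G takes 3.11 mM of J in gamma, and that gamma's tally comes to rest at 68.9 %. Before any loss of D, that is 15.5 % of D in gamma. The D readings of the maple flask sink at about 0.360 min⁻¹, a rough reading. Scaled to gamma's G, this gives 0.446 min⁻¹, so we expect 2.61 % of D in gamma at the end.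

The forecast, reading “a fast reversible G + J ⇌ D”, named epsilon and gave 33 %, 3 %, 10 % and 2.5 % for epsilon, theta, gamma and alpha, so on gamma it differs from our reckoning.

The flasks end at 25.5 %, 2.40 %, 3.01 % and 0.00871 % in that order, with epsilon highest.

    G + J → D, rate k1*[G]*[J]^1.5 (k = 530 M⁻¹·⁵ min⁻¹, Ea = 41.0 kJ mol⁻¹)
    J → Q (k = 0.400 min⁻¹, Ea = 86.0 kJ mol⁻¹)
    G + D → E (k = 6.70 M⁻¹ min⁻¹, Ea = 41.0 kJ mol⁻¹)
    (constants at 35 °C)

Gamma ends with D at 3.01 % and J at 0 %. Its tally at 4.00 min is 68.4 %, against the 68.9 % we reckoned, and G stands at 68.4 % after 40.0 min. In theta, with J at 0 % by 2.00 min, the tally stands still as well: it is 40.6 % there and 40.6 % at 4.00 min, and theta's G stands at 40.6 % after 40.0 min.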